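## Structural features

Premarineosin A holds five rings. Pyrrole A sits on C5 of ring B, a 3-methoxy-2H-pyrrole whose only sp3 atom, Cq, is the spiro centre shared with tetrahydropyran ring D. Ring D is fused through its Cm–C8' bond to a 12-membered ansa ring: C2 of the 2,5-disubstituted pyrrole C is bonded to Cm, and a (CH2)7 chain (C7' to C1') runs from C8' to C5 of the same pyrrole. All four stereocentres lie on ring D: Cq (R) and Cm (S) are neighbours, C8' (S) follows Cm, and C10' (S), which carries the methyl group, stands 1,3 to C8' across C9'H2. In the chair that keeps the two macrocycle bonds at Cm and C8' equatorial and trans, the C10' methyl and the ring B nitrogen on Cq are both axial and syn across the ring oxygen. Fragile groups are the N,O-spiroketal at Cq (acid can open it towards a conjugated azafulvene), the vinylogous imidate of ring B, and the two electron-rich N–H pyrroles; the one on Cm can stabilise a cation there. The real difficulty is the fully substituted Cq (N, O and two carbons) next to Cm, together with the 2,4-trans relation of C8' and C10' on a ring that is part of a strained pyrrolophane. The key step uses the fact that O–Cq–Cm–C8' of ring D is a 1-oxadiene once Cq is the ketone carbon of an α-keto ester and Cm=C8' is the ring-cis alkene of the ansa ring; C9'–C10' then arrives as a two-carbon enol ether and ring D closes on the finished macrocycle.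

## Logic of the disconnections

**25 from 24.** No skeletal bond is cut; the two pyrrole N–H bonds are traced back to N–S bonds. Acceptor groups on both nitrogens make the cation and alkylation chemistry before this point safe. The demand on the last step is that both N–S bonds break under base alone, because 25 does not tolerate acid.

**24 from 23.** The O–CH3 bond of ring B is cut, which leaves a vinylogous amide. This form of ring B can close and equilibrate under acid, which the methyl enol ether could not survive. The forward step must alkylate oxygen, not nitrogen, and must not liberate acid.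

**23 from 21 through 22.** The N–Cq bond (with the Cm–H bond) and then the N–C5 bond are cut, which opens ring B to an acyl alkyne and ammonia. Nitrogen is delivered to Cq from inside the molecule, the only arrangement that makes addition across the conjugated, tetrasubstituted Cq=Cm bond favourable; conjugate addition to the alkyne fixes nitrogen on C5 without a regiochemical choice. Two stereocentres and one ring disappear. The forward step must protonate a deactivated enol ether at Cm and let Cq and Cm settle in their preferred arrangement.

**21 from 17 and 19 through 20.** The C3–C4 bond is cut. The ester carbon of 17 is C3 of ring B, and the alkynyl partner brings C4, C5 and ring A in one piece. The demand is a single addition to the ester.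

**19 from 18.** The alkyne terminus is removed by a one-carbon homologation of an aldehyde, which leads back to a commercial compound.

**17 from 16.** The C10'–CH3 bond is cut back to the acetal carbon of the cycloadduct, which is a latent oxocarbenium ion. The forward step must ionise the exocyclic C–O bond and deliver methyl axially, trans to the C8' substituent.

**16 from 15.** The ring C N–S bond is cut. The acceptor group is put on only after the key step: on the macrocycle before cycloaddition it would hold the bridge on one face of the pyrrole, make the substrate planar-chiral, and reduce catalyst control to a kinetic resolution.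

**15 from 13 and 14.** The C8'–C9' and O–C10' bonds are cut (key step). Ring D and two stereocentres are removed and an achiral macrocycle remains. The forward step needs face selection by a chiral Lewis acid, a reachable s-cis oxadiene and a free N–H so that the bridge stays mobile.

**13 from 12.** The Cm=C8' bond is cut as a condensation between an aldehyde and the acidic CH2 that lies between ring C and the keto ester. This is the only polar C–C bond of the ansa ring, and cutting it gives an open-chain 2,5-disubstituted pyrrole. The forward step needs high dilution, elimination and not lactonisation, and the ring-cis geometry.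

**12 from 10 through 11; 10 from 6 and 8 through 9; 8 from 7.** The ketone of the pyruvate is traced to an oxime, and the bond between C2 of ring C and Cm is cut. A nitrosoalkene alkylates the free α-position of a 2-alkylpyrrole under weak base, which avoids azlactone hydrolysis in hot acid. The aldehyde oxidation level is already present, so no ester has to be told from the keto ester later. The forward steps must leave the aldehyde alone.

**6 from 5 from 4; 4 from 1 and 2 through 3.** The C5–C1' bond is cut as an acylation. One hydride step then removes the ketone oxygen and sets the chain end to the alcohol, and one oxidation gives the aldehyde. The demand is C2 selectivity in the acylation and an oxidation mild enough for an N–H pyrrole.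

## Other disconnections considered

**Alternative 1:** The cut is the C5–C1' bond of the ansa chain. In the forward key step, the N-Boc 5-bromopyrrolyl δ-lactone A2, which carries a hept-6-enyl chain on C8', is hydroborated with 9-BBN; the alkylborane then couples with the bromide under PdCl2(dppf) at high dilution and closes the 12-membered ring to give A1.
- In its favour: the sp3–sp2 coupling has a well-defined organometallic course and closes the ring at a bond remote from every stereocentre. The three centres Cm, C8' and C10' are set beforehand on a simple six-membered lactone. Cq arrives as a lactone carbonyl, which accepts nucleophiles without any C-protonation of a deactivated enol ether.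
- Against it here: 2-bromo-N-Boc-pyrroles are labile, and the Boc group must sit inside the forming ansa ring. The stereotriad needs its own asymmetric chemistry. A1 is still far from 25, since all of ring B and the spiro centre remain to be built.
- Comparison: as a macrocyclisation it is probably the more dependable of the two, and its handling of Cq as a carbonyl is the better one. The chosen plan forms ring D and two stereocentres in one catalytic step on an achiral macrocycle and already carries the C3 carbon of ring B on Cq, which should make it the shorter route overall.

**Alternative 2:** The cuts are the Cq–C3 and N–C5 bonds of ring B. In the forward key step the lithiated methoxyallene A5 adds through its methoxy-bearing carbon to the imidate carbon of the lactone-derived N-tosyl imidate A4; the sulfonamide nitrogen then closes onto the allene terminus to give A3. Loss of sulfinate from A3 under base would deliver 25.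
- In its favour: ring B arrives with its methoxy group, ring A and nitrogen in one operation, against four operations in the chosen plan (acylation, ammonia addition, acid closure, O-methylation). On step economy for ring B it is the better route, and it has no O- versus N-methylation question. Additions of metallated alkoxyallenes to N-sulfonyl imines followed by cyclisation are an established reaction family.
- Against it here: the electrophile is an imidate, so the tetrahedral adduct can expel the ring D alkoxide and lose the spiro centre. The aryl-substituted lithiated allene is not a standard reagent and raises α/γ regiochemistry. Both pyrrole N–H groups must be masked against the organolithium. Cq is fixed under kinetic control.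
- Comparison: mechanistically it is more convergent but less forgiving; the acid closure of the chosen plan can equilibrate Cq and Cm. It also needs A6 or A1 first, so its total length depends on alternatives 1 or 3.

**Alternative 3:** The cuts are the two C–N bonds of ring C. In the forward key step the lactone-fused cyclotridecane-1,4-dione A7 condenses with ammonium acetate (Paal–Knorr), which turns the 13-membered carbocycle into the 12-membered ansa ring of A6.
- In its favour: the Paal–Knorr reaction is among the most reliable pyrrole syntheses and is known to give 2,5-bridged pyrrolophanes from cycloalkane-1,4-diones. A 13-membered carbocycle closes more easily than a pyrrolophane. The sensitive pyrrole appears late, so no nitrogen protection is needed; on the handling of ring C it is better than the chosen plan.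
- Against it here: Cm in A7 lies between a ketone and the lactone carbonyl, so its configuration cannot be stored and must settle thermodynamically. The condensation has to contract and bend the ring, and furan formation competes. A7, with two further stereocentres and a 1,4-diketone, is a long synthesis in itself, and ring B still has to follow.
- Comparison: it is equal to the chosen plan in relying on equilibration at Cm, and better in macrocycle formation and pyrrole handling. It is weaker in step economy and makes no use of catalysis to set C8'.

Key step: step 8

Remarks on the chemistry (assumptions):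
- Sense of induction: it is assigned from the square-planar chelate model, by which the (R,R)-ligand leaves the Re face of C8' open; if the first experiment showed the opposite sense, the (S,S)-ligand would be used with no other change.
- Bridge mobility: in the free N–H macrocycle 13 the bridge is assumed to pass the N–H fast compared with the cycloaddition, so that 13 behaves as an achiral substrate.
- Structure check: 13 (E, ring-cis alkene, seven CH2 groups) and 15 (C8' S, C10' S, 2,4-cis) were checked atom by atom against 25 and are used unchanged. What is changed is the timing of the nitrogen acceptor group, the early setting of the chain-end oxidation level and the way nitrogen reaches Cq.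

## Steps

Step 1
Reactants: 1 pyrrole; 2 methyl 8-chloro-8-oxooctanoate
Product: 4 methyl 8-oxo-8-(1H-pyrrol-2-yl)octanoate, via pyrrol-1-ylmagnesium bromide 3 (not isolated)
Conditions: 1, EtMgBr, Et2O/toluene, 0 °C; then 2, −40 → 0 °C
Reagents that add atoms: none
Why: C-acylation of a pyrrolyl Grignard reagent; in a non-polar medium the magnesium salt 3 reacts with the acid chloride at C2 and not at nitrogen, and the methyl ester is too weak an electrophile for 3 at this temperature.

Step 2
Reactants: 4 methyl 8-oxo-8-(1H-pyrrol-2-yl)octanoate
Product: 5 8-(1H-pyrrol-2-yl)octan-1-ol
Conditions: LiAlH4, THF, reflux; aq. Rochelle salt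
Reagents that add atoms: none
Why: Hydride reduction; LiAlH4 takes the ester to the primary alcohol and the 2-acylpyrrole to the 2-alkylpyrrole, because the N-metallated carbinol expels aluminate to an azafulvene that accepts a second hydride.

Step 3
Reactants: 5 8-(1H-pyrrol-2-yl)octan-1-ol
Product: 6 8-(1H-pyrrol-2-yl)octanal
Conditions: SO3·pyridine, DMSO, i-Pr2NEt, CH2Cl2, 0 °C
Reagents that add atoms: none
Why: Parikh–Doering oxidation; the activated DMSO reagent at 0 °C is mild enough for an electron-rich N–H pyrrole and stops at the aldehyde.

Step 4
Reactants: 7 methyl 3-bromo-2-oxopropanoate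
Product: 8 methyl 3-bromo-2-(hydroxyimino)propanoate
Conditions: NH2OH·HCl, CHCl3/MeOH, rt
Reagents that add atoms: hydroxylamine hydrochloride, Cl.NO
Why: Oxime formation at the ketone of the α-keto ester; no base is present, so the neighbouring bromide is kept.

Step 5
Reactants: 6 8-(1H-pyrrol-2-yl)octanal; 8 methyl 3-bromo-2-(hydroxyimino)propanoate
Product: 10 methyl 2-(hydroxyimino)-3-[5-(8-oxooctyl)-1H-pyrrol-2-yl]propanoate, via methyl 2-nitrosoacrylate 9 (not isolated)
Conditions: Na2CO3, CH2Cl2, rt, slow addition of 8
Reagents that add atoms: none
Why: Base-induced 1,4-elimination of HBr from 8 gives the nitrosoalkene 9, a strong heterodiene and Michael acceptor that alkylates the free α-position C5 of the 2-alkylpyrrole (conjugate alkylation through a [4+2] adduct that re-aromatises); the aldehyde and the N–H are not touched by Na2CO3.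

Step 6
Reactants: 10 methyl 2-(hydroxyimino)-3-[5-(8-oxooctyl)-1H-pyrrol-2-yl]propanoate
Product: 12 methyl 2-oxo-3-[5-(8-oxooctyl)-1H-pyrrol-2-yl]propanoate, via imino ester 11 (not isolated)
Conditions: aq. TiCl3, NH4OAc, THF/H2O, 0 °C → rt; then pH 3, brief
Reagents that add atoms: water, O
Why: Reductive deoximation; trivalent titanium cleaves the N–O bond to the N–H imine 11, which is hydrolysed in the buffered medium, and aliphatic aldehydes are inert to aqueous TiCl3. The pyrrolylpyruvate should be largely enolised and is used at once.

Step 7
Reactants: 12 methyl 2-oxo-3-[5-(8-oxooctyl)-1H-pyrrol-2-yl]propanoate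
Product: 13 methyl 2-oxoacetate on Cm of the 12-membered ansa pyrrole with E (ring-cis) Cm=C8' alkene
Conditions: EDDA (20 mol %), 4 Å MS, toluene, 50 °C, syringe-pump addition to 1 mM
Reagents that add atoms: none
Why: Intramolecular Knoevenagel condensation at high dilution; the ammonium acetate catalyst converts the aldehyde into an iminium ion, the pyruvate enol adds through Cm and the amine leaves by E1cB elimination, so no β-hydroxy group remains that could lactonise. The E (ring-cis) alkene is the geometry the 12-membered ring accommodates and is reached under the reversible conditions.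

Step 8
Reactants: 13 ansa-pyrrole unsaturated α-keto ester; 14 ethyl vinyl ether
Product: 15 ansa methyl 2-ethoxy-3,4-dihydro-2H-pyran-6-carboxylate (C8' S; C10' S; ethoxy cis to the C8'–C7' bond)
Conditions: Cu(OTf)2 (10 mol %), (R,R)-t-Bu-box (11 mol %), 3 Å MS, THF, −40 → 0 °C
Reagents that add atoms: none
Why: Proposed new method: the ketone and ester oxygens of 13 chelate the square-planar divalent copper of the Cu(OTf)2/(R,R)-t-Bu-box complex, which lowers the LUMO of the s-cis oxadiene O=Cq–Cm=C8'. Ethyl vinyl ether then adds in a concerted, asynchronous inverse-electron-demand [4+2] cycloaddition, its CH2 carbon bonding to C8' ahead of the bond from its oxygen-bearing carbon to the ketone oxygen. The closest known reaction type is the copper bis(oxazoline)-catalysed hetero-Diels–Alder reaction of open-chain (E)-β,γ-unsaturated α-keto esters with enol ethers; new here are the ring-cis alkene held in a 12-membered ansa ring and the pyrrol-2-yl group on Cm. Ring D closes in this single cycloaddition as a 3,4-dihydro-2H-pyran (bonds C8'–C9' and O–C10'), the E geometry of 13 already being the one the ring needs. C8' (S) is set by the ligand, one tert-butyl group covering the Si face of C8' in the chelate so that the dienophile meets the Re face. C10' (S) is set by the endo transition state, which puts the ethoxy group under the diene and gives the 2,4-cis acetal. The step needs regioselectivity, secured by the match of the nucleophilic CH2 terminus with the electrophilic C8'; periselectivity over the 2-vinylpyrrole diene, secured by two-point activation of the keto ester alone; and catalyst control of the face, expected because the bridge of the free N–H macrocycle can swing to either side.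

Step 9
Reactants: 15 ansa methyl 2-ethoxy-3,4-dihydro-2H-pyran-6-carboxylate
Product: 16 N-benzenesulfonyl derivative of 15 (ring C nitrogen)
Conditions: NaH, PhSO2Cl, THF, 0 °C → rt
Reagents that add atoms: benzenesulfonyl chloride, O=S(=O)(Cl)c1ccccc1
Why: N-sulfonylation of the pyrrolide; the acceptor group shuts off azafulvene formation at Cm (which would endanger C8') and lets the ring oxygen, not the pyrrole, direct the later protonation of the enol ether. With the bridge now fused to ring D, its position is only a matter of conformation.

Step 10
Reactants: 16 N-benzenesulfonyl cycloadduct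
Product: 17 ansa methyl 2-methyl-3,4-dihydro-2H-pyran-6-carboxylate (C8' S; C10' S; methyl trans to the C8'–C7' bond)
Conditions: AlMe3, TMSOTf, CH2Cl2, −78 → −30 °C
Reagents that add atoms: trimethylaluminium, C[Al](C)C
Why: Lewis acid-mediated substitution of an acetal through an oxocarbenium ion; TMSOTf ionises the more basic exocyclic ethoxy group and AlMe3 transfers methyl along the axial trajectory anti to the pseudo-equatorial C8'–C7' bond, which gives the 2,4-trans product with the methyl axial. The ester is inert to AlMe3 at this temperature.

Step 11
Reactants: 18 1-(phenylsulfonyl)-1H-pyrrole-2-carbaldehyde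
Product: 19 2-ethynyl-1-(phenylsulfonyl)-1H-pyrrole
Conditions: TMSCHN2, LDA, THF, −78 °C → rt
Reagents that add atoms: (trimethylsilyl)diazomethane, C[Si](C)(C)C=[N+]=[N-]
Why: Colvin homologation; the lithiated silyldiazomethane adds to the aldehyde, silanolate and dinitrogen are lost and a 1,2-hydrogen shift gives the terminal alkyne, with no protic base to touch the N-sulfonyl group.

Step 12
Reactants: 17 ansa methyl 2-methyl-3,4-dihydro-2H-pyran-6-carboxylate; 19 2-ethynyl-1-(phenylsulfonyl)-1H-pyrrole
Product: 21 ansa dihydropyranyl alkynyl ketone (ynone; C3 carbonyl on Cq; alkyne to ring A), via lithium acetylide 20 (not isolated)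
Conditions: 19, n-BuLi, THF, −78 °C; BF3·OEt2; then 17, −78 °C
Reagents that add atoms: none
Why: Acylation of an alkynyllithium by an ester in the presence of BF3; the Lewis acid activates the ester and holds the tetrahedral adduct until work-up, so the ketone is released only then and is not attacked twice. The fully substituted, conjugated enol ether is not a Michael acceptor for the acetylide.

Step 13
Reactants: 21 ansa dihydropyranyl alkynyl ketone
Product: 23 spiro 1,2-dihydro-3H-pyrrol-3-one (rings B and D joined at Cq; Cq R; Cm S; C8' S; C10' S), via enaminone 22 (not isolated)
Conditions: NH3 (7 M in MeOH), THF, rt; concentrate; CSA, 4 Å MS, CH2Cl2, rt → 40 °C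
Reagents that add atoms: ammonia, N
Why: Conjugate addition of ammonia to the ynone puts nitrogen on C5 only and gives the Z, hydrogen-bonded primary enaminone 22; acid then protonates the enol ether at Cm and the enaminone nitrogen closes on the oxocarbenium carbon Cq (5-exo-trig N,O-spiroketalisation). Both new stereocentres are set under thermodynamic control, because ring closure and Cm protonation are reversible in acid: the pyrrolyl group on Cm goes equatorial, trans to the C8'–C7' bond, and nitrogen takes the axial, anomerically stabilised place on Cq, where it is also the smaller group next to the axial C10' methyl.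

Step 14
Reactants: 23 spiro 1,2-dihydro-3H-pyrrol-3-one
Product: 24 N,N'-bis(benzenesulfonyl)premarineosin A
Conditions: MeOTf, 2,6-di-tert-butyl-4-methylpyridine, CH2Cl2, 0 °C; aq. NaHCO3
Reagents that add atoms: methyl trifluoromethanesulfonate, COS(=O)(=O)C(F)(F)F
Why: O-alkylation of a vinylogous amide by a hard methylating agent; the hindered pyridine takes the proton from nitrogen, so the 3-methoxy-2H-pyrrole forms without free acid that could open the N,O-ketal. The nitrogen is flanked by the spiro centre and should not be methylated.

Step 15
Reactants: 24 N,N'-bis(benzenesulfonyl)premarineosin A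
Product: 25 premarineosin A
Conditions: KOH, MeOH/THF, 60 °C
Reagents that add atoms: none
Why: Nucleophilic cleavage of the two pyrrole sulfonamides at sulfur by hydroxide or methoxide; the N,O-spiroketal, the enol ether and the imine of ring B have no base-labile bond and no acidic C–H next to a stereocentre, so the four stereocentres should be kept.

## Compound list

1 | pyrrole | c1cc[nH]c1 | starting material
2 | methyl 8-chloro-8-oxooctanoate (acid chloride of suberic acid monomethyl ester) | COC(=O)CCCCCCC(Cl)=O | starting material
3 | pyrrol-1-ylmagnesium bromide | Br[Mg]n1cccc1 | intermediate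
4 | methyl 8-oxo-8-(1H-pyrrol-2-yl)octanoate | COC(=O)CCCCCCC(=O)c1ccc[nH]1 | intermediate
5 | 8-(1H-pyrrol-2-yl)octan-1-ol | OCCCCCCCCc1ccc[nH]1 | intermediate
6 | 8-(1H-pyrrol-2-yl)octanal | O=CCCCCCCCc1ccc[nH]1 | intermediate
7 | methyl 3-bromo-2-oxopropanoate | COC(=O)C(=O)CBr | starting material
8 | methyl 3-bromo-2-(hydroxyimino)propanoate | COC(=O)C(CBr)=NO | intermediate
9 | methyl 2-nitrosoacrylate | COC(=O)C(=C)N=O | intermediate
10 | methyl 2-(hydroxyimino)-3-[5-(8-oxooctyl)-1H-pyrrol-2-yl]propanoate | COC(=O)C(=NO)Cc1ccc(CCCCCCCC=O)[nH]1 | intermediate
11 | methyl 2-imino-3-[5-(8-oxooctyl)-1H-pyrrol-2-yl]propanoate | COC(=O)C(=N)Cc1ccc(CCCCCCCC=O)[nH]1 | intermediate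
12 | methyl 2-oxo-3-[5-(8-oxooctyl)-1H-pyrrol-2-yl]propanoate | COC(=O)C(=O)Cc1ccc(CCCCCCCC=O)[nH]1 | intermediate
13 | 12-membered ansa-pyrrole unsaturated α-keto ester: pyrrole C2–Cm(COCO2Me)=C8'H–(CH2)7–pyrrole C5, E (ring-cis) alkene, free N–H | COC(=O)C(=O)/C1=C/CCCCCCCc2ccc1[nH]2 | intermediate
14 | ethyl vinyl ether | CCOC=C | starting material
15 | ansa methyl 2-ethoxy-3,4-dihydro-2H-pyran-6-carboxylate: ring D with Cq=Cm, ester on Cq, C8' S, C10' S, ethoxy cis to the C8' chain, free N–H | COC(=O)C2=C1c3ccc(CCCCCCC[C@H]1C[C@@H](OCC)O2)[nH]3 | intermediate
16 | N-benzenesulfonyl derivative of 15 | COC(=O)C2=C1c3ccc(CCCCCCC[C@H]1C[C@@H](OCC)O2)n3S(=O)(=O)c4ccccc4 | intermediate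
17 | ansa methyl 2-methyl-3,4-dihydro-2H-pyran-6-carboxylate: C8' S, C10' S, methyl trans to the C8' chain, N-benzenesulfonyl | COC(=O)C2=C1c3ccc(CCCCCCC[C@H]1C[C@H](C)O2)n3S(=O)(=O)c4ccccc4 | intermediate
18 | 1-(phenylsulfonyl)-1H-pyrrole-2-carbaldehyde | O=Cc1cccn1S(=O)(=O)c1ccccc1 | starting material
19 | 2-ethynyl-1-(phenylsulfonyl)-1H-pyrrole | C#Cc1cccn1S(=O)(=O)c1ccccc1 | intermediate
20 | lithium acetylide of 19 | [Li]C#Cc1cccn1S(=O)(=O)c1ccccc1 | intermediate
21 | ynone: Cq of the dihydropyran 17 bonded to C(=O)–C≡C–[1-(phenylsulfonyl)pyrrol-2-yl] in place of the ester | O=C(C#Cc5cccn5S(=O)(=O)c6ccccc6)C2=C1c3ccc(CCCCCCC[C@H]1C[C@H](C)O2)n3S(=O)(=O)c4ccccc4 | intermediate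
22 | Z primary enaminone: Cq–C(=O)–CH=C(NH2)–[1-(phenylsulfonyl)pyrrol-2-yl] | N/C(=C\C(=O)C2=C1c3ccc(CCCCCCC[C@H]1C[C@H](C)O2)n3S(=O)(=O)c4ccccc4)c5cccn5S(=O)(=O)c6ccccc6 | intermediate
23 | spiro 1,2-dihydro-3H-pyrrol-3-one: ring B as NH–C5(ring A)=C4H–C3(=O) on spiro Cq; Cq R, Cm S, C8' S, C10' S; both pyrroles N-benzenesulfonyl | O=C1C=C(c5cccn5S(=O)(=O)c6ccccc6)N[C@]12O[C@@H](C)C[C@@H]1CCCCCCCc3ccc(n3S(=O)(=O)c4ccccc4)[C@H]12 | intermediate
24 | N,N'-bis(benzenesulfonyl)premarineosin A | COC1=CC(c5cccn5S(=O)(=O)c6ccccc6)=N[C@]12O[C@@H](C)C[C@@H]1CCCCCCCc3ccc(n3S(=O)(=O)c4ccccc4)[C@H]12 | intermediate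
25 | premarineosin A (Cq R, Cm S, C8' S, C10' S) | COC1=CC(c2ccc[nH]2)=N[C@]12O[C@@H](C)C[C@@H]1CCCCCCCc3ccc([nH]3)[C@H]12 | target

## Step count and least certain steps

Total: 15 steps. Longest linear sequence: 13 steps (1, 2, 3, 5, 6, 7, 8, 9, 10, 12, 13, 14, 15); steps 4 and 11 are one-step branches.

**Step 8 (key step, proposed new method).** Three things are most likely to go wrong. The rate may be low, because the s-cis oxadiene places the chelated ester next to the pyrrole on Cm and the pyrrole feeds electron density towards C8'. Face selection may be poor if the bridge of 13 does not pass the N–H fast enough, so that the catalyst only resolves two slowly interconverting planar forms. The free pyrrole β-positions may be alkylated by vinyl ether-derived cations. The fallback uses known auxiliary control in place of catalyst control and sets out from 13. Transvinylation of methyl (R)-mandelate with 14 (Hg(OAc)2 cat.) would give methyl (R)-2-phenyl-2-(vinyloxy)acetate F1. The Eu(fod)3-catalysed inverse-demand hetero-Diels–Alder reaction of 13 with F1 (a known reaction of unsaturated α-keto esters with chiral vinyl ethers, which tolerates N–H groups) would give the mandelyl acetal F2; the antipode of the auxiliary is taken if it proves to be the one matched to the Re face of C8'. N-Sulfonylation as in step 9 would give F3, and AlMe3/TMSOTf as in step 10 would replace the auxiliary alkoxy group by methyl, so that the route is rejoined at 17.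

**Step 13.** The enaminone buffers the acid, so C-protonation of the deactivated enol ether at Cm may be too slow. Ring D may open instead to a conjugated 2-alkylidene pyrrolinone, or Cq and Cm may not converge on one diastereomer. The fallback sets out from 17 and brings nitrogen in first, onto the non-basic ester. A Ritter reaction (TfOH, MeCN, −20 °C, then water) would give the N-acetyl N,O-ketal ester F4. Dieckmann closure (LiHMDS, THF) would give the spiro tetramic acid F5, and O-methylation (TMSCHN2) the 4-methoxy-3-pyrrolin-2-one F6. Tf2O/2,6-lutidine would give the imidoyl triflate F7, and Suzuki coupling with N-Boc-pyrrol-2-ylboronic acid (Pd(PPh3)4, zerovalent palladium, K2CO3) the N-Boc, N'-benzenesulfonyl compound F8. KOH/MeOH as in step 15 removes both nitrogen groups and rejoins the route at 25.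

**Step 7.** The aldol adduct may lactonise onto the keto ester to a butenolide and not dehydrate, the aldehyde may oligomerise, or the pyrrole nitrogen may be acylated by the keto ester. The fallback sets out from 12 and closes the ring through an ether that cannot lactonise. Selective acetalisation of the aldehyde (HC(OMe)3, MeOH, PPTS) would give the dimethyl acetal F9. A Mukaiyama aldol macrocyclisation (TMSOTf, i-Pr2NEt, CH2Cl2, high dilution; silyl enol ether and oxocarbenium ion formed in the flask) would give the β-methoxy keto ester macrocycle F10. Elimination of methanol with DBU rejoins the route at 13.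

**Step 10.** Ionisation may take the ring oxygen and not the ethoxy group, the cation may lose a proton to a 4H-pyran, or methyl may be delivered to both faces. The fallback sets out from 16 and changes leaving group and nucleophile. Benzenesulfinic acid/CaCl2 would give the anomeric sulfone F11, which with a methylzinc reagent (MeMgBr, ZnBr2, THF) is substituted under much weaker Lewis acidity, again by axial attack; the route is rejoined at 17.

**Step 15.** The sulfonamide of the electron-rich, hindered ring C pyrrole may cleave slowly, and long heating in base may degrade the chromophore of ring B. The fallback sets out from 23 and reverses the order. KOH/MeOH on the more robust vinylogous amide would give the doubly N–H spiro pyrrolinone F12, and O-methylation as in step 14 then gives 25 directly.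

## Further compounds

F1 | step 8 | methyl (R)-2-phenyl-2-(vinyloxy)acetate | C=CO[C@@H](C(=O)OC)c1ccccc1
F2 | step 8 | cycloadduct of 13 with F1 (mandelyl acetal in place of the ethyl acetal of 15) | COC(=O)C2=C1c3ccc(CCCCCCC[C@H]1C[C@@H](O[C@@H](C(=O)OC)c4ccccc4)O2)[nH]3
F3 | step 8 | N-benzenesulfonyl derivative of F2 | COC(=O)C2=C1c3ccc(CCCCCCC[C@H]1C[C@@H](O[C@@H](C(=O)OC)c4ccccc4)O2)n3S(=O)(=O)c5ccccc5
F4 | step 13 | N-acetyl N,O-ketal ester (acetamido and ester on Cq, H on Cm) | COC(=O)[C@]2(NC(C)=O)O[C@@H](C)C[C@@H]1CCCCCCCc3ccc(n3S(=O)(=O)c4ccccc4)[C@H]12
F5 | step 13 | spiro tetramic acid (pyrrolidine-2,4-dione on Cq) | O=C1CC(=O)N[C@]12O[C@@H](C)C[C@@H]1CCCCCCCc3ccc(n3S(=O)(=O)c4ccccc4)[C@H]12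
F6 | step 13 | spiro 4-methoxy-3-pyrrolin-2-one | COC1=CC(=O)N[C@]12O[C@@H](C)C[C@@H]1CCCCCCCc3ccc(n3S(=O)(=O)c4ccccc4)[C@H]12
F7 | step 13 | imidoyl triflate of F6 | COC1=CC(OS(=O)(=O)C(F)(F)F)=N[C@]12O[C@@H](C)C[C@@H]1CCCCCCCc3ccc(n3S(=O)(=O)c4ccccc4)[C@H]12
F8 | step 13 | premarineosin A with N-Boc on ring A and N-benzenesulfonyl on ring C | COC1=CC(c5cccn5C(=O)OC(C)(C)C)=N[C@]12O[C@@H](C)C[C@@H]1CCCCCCCc3ccc(n3S(=O)(=O)c4ccccc4)[C@H]12
F9 | step 7 | methyl 3-[5-(8,8-dimethoxyoctyl)-1H-pyrrol-2-yl]-2-oxopropanoate | COC(=O)C(=O)Cc1ccc(CCCCCCCC(OC)OC)[nH]1
F10 | step 7 | β-methoxy keto ester macrocycle (methoxy on C8', H on Cm) | COC(=O)C(=O)C1C(OC)CCCCCCCc2ccc1[nH]2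
F11 | step 10 | anomeric sulfone (benzenesulfonyl on C10' in place of the ethoxy group of 16) | COC(=O)C2=C1c3ccc(CCCCCCC[C@H]1CC(S(=O)(=O)c5ccccc5)O2)n3S(=O)(=O)c4ccccc4
F12 | step 15 | spiro pyrrol-3(2H)-one with both pyrroles N–H | O=C1C=C(c5ccc[nH]5)N[C@]12O[C@@H](C)C[C@@H]1CCCCCCCc3ccc([nH]3)[C@H]12
A1 | alternative 1 | N-Boc pyrrolophane δ-lactone | O=C2O[C@@H](C)C[C@@H]1CCCCCCCc3ccc(n3C(=O)OC(C)(C)C)[C@H]12
A2 | alternative 1 | δ-lactone with hept-6-enyl on C8' and N-Boc-5-bromopyrrol-2-yl on Cm | O=C1O[C@@H](C)C[C@H](CCCCCC=C)[C@H]1c1ccc(Br)n1C(=O)OC(C)(C)C
A3 | alternative 2 | N-tosyl spiro 3-methoxy-2,5-dihydropyrrole | COC1=CC(c2ccc[nH]2)N(S(=O)(=O)c2ccc(C)cc2)[C@]13O[C@@H](C)C[C@@H]1CCCCCCCc4ccc([nH]4)[C@H]13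
A4 | alternative 2 | N-tosyl imidate of the pyrrolophane δ-lactone | Cc1ccc(cc1)S(=O)(=O)N=C2O[C@@H](C)C[C@@H]1CCCCCCCc3ccc([nH]3)[C@H]12
A5 | alternative 2 | 1-lithio-1-methoxy-3-(pyrrol-2-yl)allene (nitrogen masked in practice) | COC([Li])=C=Cc1ccc[nH]1
A6 | alternative 3 | pyrrolophane δ-lactone | O=C2O[C@@H](C)C[C@@H]1CCCCCCCc3ccc([nH]3)[C@H]12
A7 | alternative 3 | lactone-fused cyclotridecane-1,4-dione | O=C2O[C@@H](C)C[C@@H]1CCCCCCCC(=O)CCC(=O)[C@H]12
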